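**Retrosynthetic overview**

- The target is reached from a benzyl-protected depside by hydrogenolysis. Before that, the C3 formyl group of ring A is installed by an ortho-directed Rieche formylation, which also unmasks the ring B aldehyde.
- The strategy rests on the substitution of ring A: C1 bears the ester carbonyl, C2 an OH, C3 the late formyl group, C4 an OMe, C5 an H and C6 a CH3. The C1–C6 edge with its carbonyl is therefore a but-2-ynoate, and C2–C3–C4–C5 is a 1,3-dioxygenated butadiene.
- Ring A is disconnected at C1–C2 and C5–C6 by a Diels–Alder/aromatisation. The partners are the but-2-ynoate of the fully protected ring B phenol and 1,3-dimethoxy-1-(trimethylsilyloxy)buta-1,3-diene, made from methyl (E)-3-methoxybut-2-enoate.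
- Ring B is bought as an aromatic ring (orsellinic acid). It is converted into the benzyl ester, formylated at C3 and oxygenated at C5 by Elbs oxidation. The C5 sulfate masks that oxygen while O2 and O4 are benzylated; acetalisation and acylation with but-2-ynoic acid follow.
- Ring order: ring B is preformed; ring A is built on the ester carbon in the key step.

Key step: step 8

Remark: orsellinic acid is taken as the purchased ring B starting material, because the ring B carboxyl must be a benzyl ester from the start; a methyl ester could not be removed at the end without cleaving the depside ester.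
Remark: salt 4 is carried forward as the crude freeze-dried solid, which also contains K2SO4. The diene is drawn with the silyloxy group cis to C3; either ketene acetal geometry leads to the same aromatic product.

**Route**

Step 1
Reactants: 1 orsellinic acid (2,4-dihydroxy-6-methylbenzoic acid)
Product: 2 benzyl orsellinate (benzyl 2,4-dihydroxy-6-methylbenzoate)
Conditions: BnBr, KHCO3, DMF, rt
Reagents that add atoms: benzyl bromide, BrCc1ccccc1
Why: KHCO3 ionises only the carboxylic acid, so SN2 O-alkylation of the carboxylate should give the benzyl ester selectively at room temperature, where the acid does not decarboxylate.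

Step 2
Reactants: 2 benzyl orsellinate
Product: 3 benzyl haematommate (benzyl 3-formyl-2,4-dihydroxy-6-methylbenzoate)
Conditions: Cl2CHOMe, TiCl4, CH2Cl2, 0 °C; aq HCl work-up
Reagents that add atoms: dichloromethyl methyl ether, COC(Cl)Cl (formyl carbon); water, O (aldehyde oxygen)
Why: Rieche formylation of the aryloxytitanium trichloride (ArOTiCl3) should deliver the electrophile to C3, which is ortho to both oxygens, in preference to C5, which is crowded by the C6 methyl group; any 5-formyl isomer should be removable by crystallisation.

Step 3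
Reactants: 3 benzyl haematommate
Product: 4 potassium 5-(benzyloxycarbonyl)-3-formyl-2,4-dihydroxy-6-methylphenyl sulfate
Conditions: K2S2O8, 2 M aq KOH, pyridine, 0 °C → rt; H2SO4 to pH 6; Et2O wash; freeze-dry
Reagents that add atoms: potassium peroxodisulfate, [K+].[K+].[O-]S(=O)(=O)OOS(=O)(=O)[O-]
Why: In the Elbs persulfate oxidation the phenoxide attacks the peroxide oxygen through the carbon para to C2–O−; C5 is the only unsubstituted ring carbon, so the aryl sulfate should form there and keep the new oxygen masked.

Step 4
Reactants: 4 potassium aryl sulfate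
Product: 6 benzyl 2,4-bis(benzyloxy)-3-formyl-5-hydroxy-6-methylbenzoate, via bis(benzyl ether) aryl sulfate potassium salt 5 (not isolated)
Conditions: BnBr, K2CO3, Bu4NI (cat.), DMF, 50 °C; filter, concentrate; then 1 M HCl, THF, 50 °C
Reagents that add atoms: benzyl bromide, BrCc1ccccc1
Why: Williamson etherification should benzylate the two free phenols while the non-nucleophilic sulfate monoester protects O5 (the alkylation variant of the Elbs procedure), and acid-catalysed S–O hydrolysis of the aryl sulfate should then free the C5 phenol alone.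

Step 5
Reactants: 6 benzyl 2,4-bis(benzyloxy)-3-formyl-5-hydroxy-6-methylbenzoate
Product: 7 benzyl 2,4-bis(benzyloxy)-3-(dimethoxymethyl)-5-hydroxy-6-methylbenzoate
Conditions: HC(OMe)3, MeOH, TsOH·H2O (cat.), rt; Et3N quench
Reagents that add atoms: trimethyl orthoformate, COC(OC)OC; methanol, CO
Why: Acid-catalysed acetalisation driven by the orthoformate as water scavenger should work because, after benzylation, the aldehyde is no longer hydrogen bonded to an ortho hydroxyl group; the hindered benzyl ester does not transesterify.

Step 6
Reactants: 7 benzyl 2,4-bis(benzyloxy)-3-(dimethoxymethyl)-5-hydroxy-6-methylbenzoate; 8 but-2-ynoic acid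
Product: 9 benzyl 2,4-bis(benzyloxy)-5-(but-2-ynoyloxy)-3-(dimethoxymethyl)-6-methylbenzoate
Conditions: DCC, DMAP (5 mol%), CH2Cl2, 0 °C → rt
Reagents that add atoms: none
Why: Steglich carbodiimide esterification should succeed because the small linear alkynoic acid reaches the di-ortho-substituted phenol, and low temperature with little DMAP limits isomerisation to the allenoate; the anhydrous medium spares the acetal.

Step 7
Reactants: 10 methyl (E)-3-methoxybut-2-enoate
Product: 12 (1Z)-1,3-dimethoxy-1-(trimethylsilyloxy)buta-1,3-diene, via lithium 1,3-dimethoxybuta-1,3-dien-1-olate 11 (not isolated)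
Conditions: LiN(i-Pr)2 (commercial solution), THF, −78 °C; Me3SiCl, −78 °C → rt; distil under reduced pressure
Reagents that add atoms: chlorotrimethylsilane, C[Si](C)(C)Cl; lithium diisopropylamide, CC(C)[N-]C(C)C.[Li+] (lithium of 11 only)
Why: Gamma-deprotonation of the vinylogous carbonate gives the extended dienolate, and O-silylation of it is the standard preparation of this silyl ketene acetal diene.

Step 8
Reactants: 9 benzyl 2,4-bis(benzyloxy)-5-(but-2-ynoyloxy)-3-(dimethoxymethyl)-6-methylbenzoate; 12 (1Z)-1,3-dimethoxy-1-(trimethylsilyloxy)buta-1,3-diene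
Product: 15 benzyl 2,4-bis(benzyloxy)-3-(dimethoxymethyl)-5-[(2-hydroxy-4-methoxy-6-methylbenzoyl)oxy]-6-methylbenzoate, via cyclohexa-1,4-diene cycloadduct 13 (not isolated), via aryl trimethylsilyl ether 14 (not isolated)
Conditions: 12 (4 equiv, in two portions), toluene, 110 °C, sealed tube; then Bu4NF, AcOH, THF, 0 °C
Reagents that add atoms: none
Why: The electron-rich ketene acetal diene 12 and the electron-poor aryl ynoate 9 should combine in a thermal, asynchronous, normal-demand [4+2] cycloaddition that joins the CH2 terminus of the diene to the methyl-bearing alkyne carbon (C5–C6) and the ketene acetal carbon to the alkyne carbon next to the carbonyl (C1–C2), giving cyclohexa-1,4-diene 13. The closest known reaction type is the Diels–Alder/aromatisation of 1-alkoxy-1-silyloxy-3-alkoxybutadienes with acetylenic esters, which gives 2-hydroxy-4-alkoxybenzoates. Ring A is closed by this single intermolecular cycloaddition (two new sigma bonds, six-membered ring); 1,4-elimination of methanol across C2 and C5 then aromatises it to silyl ether 14, which buffered fluoride converts into phenol 15. The only new stereocentre, the ketal carbon C2 of 13, forms as a racemate and is erased on aromatisation, so no stereocontrol is needed. The step needs the orientation that places the oxygenated ketene acetal carbon at C2 and retention of that oxygen: the first is secured by the matched polarisation of 12 (largest HOMO coefficient at the CH2 terminus) and 9 (largest LUMO coefficient at the beta carbon), the second by the stronger Si–O bond, and desilylation of any surviving ketal 13 converges on the same phenol through its dienone tautomer. The neutral conditions should leave the acetal, the benzyl ethers, the benzyl ester and the aryl ester untouched, and the hexasubstituted ring B offers no competing reaction site.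

Step 9
Reactants: 15 protected depside lacking the ring A formyl group
Product: 16 benzyl 2,4-bis(benzyloxy)-3-formyl-5-[(3-formyl-2-hydroxy-4-methoxy-6-methylbenzoyl)oxy]-6-methylbenzoate
Conditions: Cl2CHOMe, TiCl4, CH2Cl2, −20 → 0 °C; then 1 M HCl, THF, rt
Reagents that add atoms: dichloromethyl methyl ether, COC(Cl)Cl (formyl carbon); water, O (both aldehyde oxygens)
Why: In this Rieche formylation the ring A phenol becomes an aryloxytitanium trichloride (ArOTiCl3) chelated to the ester carbonyl, which should deliver the electrophile to the ortho carbon C3 in preference to C5; ring B has no free position, and the acetal ionised by TiCl4 is hydrolysed to the aldehyde on acidic work-up.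

Step 10
Reactants: 16 benzyl-protected dialdehyde depside
Product: 17 3-formyl-5-[(3-formyl-2-hydroxy-4-methoxy-6-methylbenzoyl)oxy]-2,4-dihydroxy-6-methylbenzoic acid
Conditions: H2 (1 atm), 10% Pd/C, EtOAc, rt; stop after uptake of 3 equiv H2
Reagents that add atoms: none
Why: Catalytic hydrogenolysis should cleave the benzylic C–O bonds of the two ethers and the ester, while the depside ester has no benzylic C–O bond and the aryl aldehydes, hydrogen bonded to ortho hydroxyl groups once debenzylated, are reduced much more slowly.

**Compound list**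

1 | orsellinic acid (2,4-dihydroxy-6-methylbenzoic acid) | Cc1cc(O)cc(O)c1C(=O)O | starting material
2 | benzyl orsellinate (benzyl 2,4-dihydroxy-6-methylbenzoate) | Cc1cc(O)cc(O)c1C(=O)OCc1ccccc1 | intermediate
3 | benzyl haematommate (benzyl 3-formyl-2,4-dihydroxy-6-methylbenzoate) | Cc1cc(O)c(C=O)c(O)c1C(=O)OCc1ccccc1 | intermediate
4 | potassium 5-(benzyloxycarbonyl)-3-formyl-2,4-dihydroxy-6-methylphenyl sulfate | Cc1c(OS(=O)(=O)[O-])c(O)c(C=O)c(O)c1C(=O)OCc1ccccc1.[K+] | intermediate
5 | potassium 2,4-bis(benzyloxy)-5-(benzyloxycarbonyl)-3-formyl-6-methylphenyl sulfate | Cc1c(OS(=O)(=O)[O-])c(OCc2ccccc2)c(C=O)c(OCc2ccccc2)c1C(=O)OCc1ccccc1.[K+] | intermediate (not isolated)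
6 | benzyl 2,4-bis(benzyloxy)-3-formyl-5-hydroxy-6-methylbenzoate | Cc1c(O)c(OCc2ccccc2)c(C=O)c(OCc2ccccc2)c1C(=O)OCc1ccccc1 | intermediate
7 | benzyl 2,4-bis(benzyloxy)-3-(dimethoxymethyl)-5-hydroxy-6-methylbenzoate | COC(OC)c1c(OCc2ccccc2)c(O)c(C)c(C(=O)OCc2ccccc2)c1OCc1ccccc1 | intermediate
8 | but-2-ynoic acid | CC#CC(=O)O | starting material
9 | benzyl 2,4-bis(benzyloxy)-5-(but-2-ynoyloxy)-3-(dimethoxymethyl)-6-methylbenzoate | CC#CC(=O)Oc1c(C)c(C(=O)OCc2ccccc2)c(OCc2ccccc2)c(C(OC)OC)c1OCc1ccccc1 | intermediate
10 | methyl (E)-3-methoxybut-2-enoate | CO/C(C)=C/C(=O)OC | starting material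
11 | lithium 1,3-dimethoxybuta-1,3-dien-1-olate | C=C(OC)/C=C(/OC)[O-].[Li+] | intermediate (not isolated)
12 | (1Z)-1,3-dimethoxy-1-(trimethylsilyloxy)buta-1,3-diene | C=C(OC)/C=C(/OC)O[Si](C)(C)C | intermediate
13 | racemic benzyl 2,4-bis(benzyloxy)-3-(dimethoxymethyl)-5-{[4,6-dimethoxy-2-methyl-6-(trimethylsilyloxy)cyclohexa-1,4-diene-1-carbonyl]oxy}-6-methylbenzoate | COC1=CC(OC)(O[Si](C)(C)C)C(C(=O)Oc2c(C)c(C(=O)OCc3ccccc3)c(OCc3ccccc3)c(C(OC)OC)c2OCc2ccccc2)=C(C)C1 | intermediate (not isolated)
14 | benzyl 2,4-bis(benzyloxy)-3-(dimethoxymethyl)-5-{[4-methoxy-6-methyl-2-(trimethylsilyloxy)benzoyl]oxy}-6-methylbenzoate | COc1cc(C)c(C(=O)Oc2c(C)c(C(=O)OCc3ccccc3)c(OCc3ccccc3)c(C(OC)OC)c2OCc2ccccc2)c(O[Si](C)(C)C)c1 | intermediate (not isolated)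
15 | benzyl 2,4-bis(benzyloxy)-3-(dimethoxymethyl)-5-[(2-hydroxy-4-methoxy-6-methylbenzoyl)oxy]-6-methylbenzoate | COc1cc(C)c(C(=O)Oc2c(C)c(C(=O)OCc3ccccc3)c(OCc3ccccc3)c(C(OC)OC)c2OCc2ccccc2)c(O)c1 | intermediate
16 | benzyl 2,4-bis(benzyloxy)-3-formyl-5-[(3-formyl-2-hydroxy-4-methoxy-6-methylbenzoyl)oxy]-6-methylbenzoate | COc1cc(C)c(C(=O)Oc2c(C)c(C(=O)OCc3ccccc3)c(OCc3ccccc3)c(C=O)c2OCc2ccccc2)c(O)c1C=O | intermediate
17 | 3-formyl-5-[(3-formyl-2-hydroxy-4-methoxy-6-methylbenzoyl)oxy]-2,4-dihydroxy-6-methylbenzoic acid | COc1cc(C)c(C(=O)Oc2c(C)c(C(=O)O)c(O)c(C=O)c2O)c(O)c1C=O | target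

**Step count and risks**

Total step count: 10. Longest linear sequence: 9 steps (steps 1–6 and 8–10); step 7 is a one-step side branch.

Steps most likely to fail:

1. Step 8. The cycloaddition to the beta-methyl-substituted ynoate may be slower than thermal decomposition or polymerisation of the diene, or the adduct may aromatise with loss of the silyloxy group instead of methanol. Fallback: ring A is bought in as an intact acid and joined by classical depside esterification. The fallback sets out from 2 and 7 and returns at 15. Benzyl orsellinate 2 is methylated at the non-chelated 4-OH (MeI, K2CO3, acetone) to give benzyl 2-hydroxy-4-methoxy-6-methylbenzoate F1. Hydrogenolysis (H2, Pd/C, EtOAc) gives 2-hydroxy-4-methoxy-6-methylbenzoic acid F2. Condensation of this acid with phenol 7 using DCC in toluene, which tolerates the acetal, should give 15.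

2. Step 9. Formylation may occur at C5 instead of C3, or TiCl4 may cleave the ring B benzyl ethers and the benzyl cations may alkylate ring A. Fallback: the formyl group is carried in on a preformed ring A acid. The fallback sets out from 3 and 6 and returns at 16. Benzyl haematommate 3 is methylated selectively at the 4-OH (MeI, K2CO3, acetone) to give benzyl 3-formyl-2-hydroxy-4-methoxy-6-methylbenzoate F3. Hydrogenolysis (H2, Pd/C, EtOAc) gives 3-formyl-2-hydroxy-4-methoxy-6-methylbenzoic acid F4. Esterification of this acid with phenol 6 by (CF3CO)2O in toluene should give 16 directly.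

3. Step 3 (with step 4). The electron-poor phenol may be oxidised only sluggishly by persulfate, or the sulfate may hydrolyse before benzylation, which would lose the differentiation of the three phenols. Fallback: the C5 oxygen is introduced through a halide. The fallback sets out from 3 and returns at 7. Bromination of 3 at its only free position (NBS, MeCN, 0 °C) gives benzyl 5-bromo-3-formyl-2,4-dihydroxy-6-methylbenzoate F5. Benzylation (BnBr, K2CO3, DMF) gives benzyl 2,4-bis(benzyloxy)-5-bromo-3-formyl-6-methylbenzoate F6. Acetalisation (HC(OMe)3, MeOH, TsOH cat.) gives benzyl 2,4-bis(benzyloxy)-5-bromo-3-(dimethoxymethyl)-6-methylbenzoate F7. Palladium-catalysed hydroxylation of the aryl bromide (Pd2(dba)3, 2-di-tert-butylphosphino-2',4',6'-triisopropylbiphenyl, KOH, dioxane–water, 90 °C) should give phenol 7.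

Further compounds
F1 | step 8 | benzyl 2-hydroxy-4-methoxy-6-methylbenzoate | COc1cc(C)c(C(=O)OCc2ccccc2)c(O)c1
F2 | step 8 | 2-hydroxy-4-methoxy-6-methylbenzoic acid | COc1cc(C)c(C(=O)O)c(O)c1
F3 | step 9 | benzyl 3-formyl-2-hydroxy-4-methoxy-6-methylbenzoate | COc1cc(C)c(C(=O)OCc2ccccc2)c(O)c1C=O
F4 | step 9 | 3-formyl-2-hydroxy-4-methoxy-6-methylbenzoic acid | COc1cc(C)c(C(=O)O)c(O)c1C=O
F5 | step 3 | benzyl 5-bromo-3-formyl-2,4-dihydroxy-6-methylbenzoate | Cc1c(Br)c(O)c(C=O)c(O)c1C(=O)OCc1ccccc1
F6 | step 3 | benzyl 2,4-bis(benzyloxy)-5-bromo-3-formyl-6-methylbenzoate | Cc1c(Br)c(OCc2ccccc2)c(C=O)c(OCc2ccccc2)c1C(=O)OCc1ccccc1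
F7 | step 3 | benzyl 2,4-bis(benzyloxy)-5-bromo-3-(dimethoxymethyl)-6-methylbenzoate | Cc1c(Br)c(OCc2ccccc2)c(C(OC)OC)c(OCc2ccccc2)c1C(=O)OCc1ccccc1
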